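The vessel is closed and stirred: solid substrate dissolves in it, gas held at 31 mM enters the solution, and target forms.

| flask | solid substrate | gas | remark | time |
|---|---|---|---|---|
| Sunday's | 0.15 M | 31 mM (held) | run made earlier |  |
| flask | 0.10 M | 31 mM (held) |  | 10 d |

- Sunday's (time / h: target / %, dissolved substrate / %, solid substrate / %): 2.50: 0, 17.1, 82.7; 8.00: 0, 16.8, 84.0; 15.0: 4.0, 15.8, 77.6; 20.0: 3.8, 18.3, 75.8; 30.0: 5.3, 17.4, 73.9; 40.0: 9.2, 18.7, 68.6; 50.0: 12.1, 16.4, 62.4

(readings scatter by 1 percentage point)

- given per volume of solution although it is solid: solid substrate
- the numbers in the tables scatter with a standard deviation of 1 percentage point
- at the start none of the solid substrate is in solution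
- at the start none of the gas is in solution
- dissolved substrate means what is dissolved; the solid is not counted in it

- teal: doubling the solubility of the solid substrate, all else as stated
- grey: doubling the dissolution coefficient of the solid substrate, all else as stated
- amber: doubling the saturation concentration of gas, all else as stated
- ochre: doubling the transfer coefficient of the gas, all else as stated

1. how much target there is at 10 d, in percent of the solid substrate charged
2. concentration of dissolved substrate in solution at 5.0 d, in percent of saturation
3. the change that raises the amount of target at 10 d, in percent of the solid substrate charged most ("none" if none brings more than 2 percentage points) (teal / grey / amber / ochre / none)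
4. amount of target at 10 d, in percent of the solid substrate charged, after ochre

Sunday's flask and this flask differ in charge and in time. In Sunday's run dissolved substrate stays level at a mean of 25.8 mM, so I take both solutions to behave alike while solid lies there. But from 30.0 h on, the readings fall short of the charge: this gap grows at 0.200 mM/h, beside 0.510 mM/h for target. I define the target share φ as target's rate over target's rate plus the gap's rate, the selectivity: 71.8% as read from these scattered readings, my first answer for target at 10 d.

I put that answer back in and ask how much is consumed. In Sunday's run solid falls at d = 0.641 mM/h as read. At d I reckon that Sunday's charge lasts 194 h, longer than its last reading, which still shows 62.4% solid. At d I reckon that this flask's solid lasts 116 h, too near 120 h for me to commit on saturation there. After that I let this flask's solution decay with the rate constant d over its concentration, and I reckon 1.18 mM dissolved at 10 d, so I reckon 71.0% target. If target's rate follows the gas, amber lifts φ to 83.6%, so I choose amber.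

The forecast gives 85%, 99%, amber and 86% after ochre: “Gas therefore stays near saturation, and the reaction itself limits”.

The flask gives 70.2%, 98.6%, amber with 13 percentage points gained, and 72.3% after ochre.

    2 dissolved substrate → side product (k = 0.140 /M/h)
    solid substrate ⇌ dissolved substrate, rate k2*(cs2 - [dissolved substrate]) while solid is left; crystals form when [dissolved substrate] > cs2 (solubility = 26.0 mM, k = 1.70 /h)
    dissolved substrate + coupling partner → target (k = 0.620 /M/h)
    gas ⇌ coupling partner, rate k4*(csat - [coupling partner]) (kL = 0.110 /h)

The gap is side product, and the flask's share of target at 10.0 d is 72.0%. On the neighbour flask with 0.17 M of solid substrate, the same reckoning gives the solid 225 h and puts 17.8 mM in solution at 10 d, so φ gives 64.3%. That neighbour flask holds 58.8% target and 25.9% side product at 10 d, with 15% of its charge still there, solid or dissolved, of which 0.242% is solid, and its share of target is 69.4%.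

Readings and results are calculated for substances that don't exist; the scatter is artificial.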